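## Structural features

The target is a 3,3'-linked dimer of two 4-aryl-3,4-dihydrocoumarins. The unprimed unit (ring A) carries hydroxyls at C5 and C7, the primed unit (ring B) at C5', C6', C7' and C8', and each C4 carries a 4-hydroxyphenyl group. The four stereocentres C4, C3, C3' and C4' are contiguous. Each lactone is 3,4-cis and the two halves are heterochiral (3R,4S against 3'S,4'R), so the open-chain succinate core C2–C3–C3'–C2' has the meso-like arrangement. C3 and C3' lie α to aryl-ester carbonyls and epimerise with base, and C4 and C4' are doubly benzylic methines next to very electron-rich arenes and can ionise in strong acid. The 1,2,3,4-tetrahydroxybenzene of ring B is oxidised by air, so the free polyphenol can only be released at the end. The real difficulty is the stereotetrad with its two diarylmethines, together with the hexasubstituted benzene of ring B. The key step uses the fact that this benzene (C4a', C5', C6', C7', C8', C8a') is the sum of a squarate (C5'–C8' with four oxygens) and the two carbons of an alkyne on C4' (C4a' and C8a').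

## Logic of the disconnections

**27 to 26.** The O1–C2 lactone bond of ring A and all eight O-methyl groups of 26 (seven aryl ethers, one ester) are removed in thought. This keeps the air-sensitive polyphenol and the second epimerisable lactone out of the route until the last operation. The forward step must demethylate fully and close ring A without touching C3 or C4.

**26 to 24 (through 25).** The O1'–C8a' bond is cut, which turns the ring B hydroquinone lactone into a quinone with a free C2' acid. The ring B oxygen at C8a' then need not be carried through the synthesis. The forward step must add the acid to the only unsubstituted quinone carbon and needs a C2' ester that can be freed without base.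

**24 to 22.** The C4a'–C5' bond is cut and ring B reverts to a squarate-derived hydroxycyclobutenone and an alkyne. A hexasubstituted arene is exchanged for a C≡C bond on C4'. The forward step must close the six-membered ring in neutral medium and leave all four stereocentres alone.

**22 to 20 and 21.** The bond between the alkyne terminus and the carbinol carbon is cut. 20 leads back through 19 to 18 by protecting-group changes only. The alkyne is carried with a triisopropylsilyl group so that it survives hydroperoxide and amide bases, and the C2' acid is masked as the tert-butyl ester only after C3 is settled. The forward step needs a lithium acetylide formed without enolising either ester.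

**18 to 17.** Only the C3–H bond changes. C3 is α to the single ester while the neighbouring acid is a carboxylate, so it can be corrected last by enolisation and protonation. The forward step needs regioselective enolisation and face-selective protonation.

**17 to 15 and 16.** The C4–aryl bond to ring A is cut. The diarylmethine becomes a benzylic C–O bond plus a symmetrical, strongly nucleophilic arene. The forward step must control the face of a benzylic cation next to C3.

**15 to 13 and 1.** The C3–C4 bond is cut, leaving an unsubstituted CH2 next to the methyl ester and an aldehyde. The forward aldol must be regioselective and give one configuration at C3; the carbinol configuration does not matter.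

**13 to 12, then 10 and 11.** The C3'–C3 bond is cut. This is the only succinate bond that can be made by SN2 on a primary halide. The forward alkylation must set C3' next to the existing C4', so an auxiliary is used.

**10 to 7 and 8; 7 to 5; 5 to 3 and 4; 3 to 1 and 2.** The C4'–alkyne bond is cut at a doubly activated alkylidene. The whole chain then starts from one aldehyde, a malonate equivalent and a silylacetylene. The forward step must be enantioselective, as it sets the absolute configuration on which all later centres depend.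

## Other disconnections considered

**Alternative 1:** The cut reconnects C4 to C4' to give cyclobutane A2, then opens A2 by a [2+2] cut through C3–C3' and C4–C4' to the disiloxane-tethered bis(4-arylcoumarin) A1.
- Forward key step: irradiation of A1 joins the two C3=C4 bonds head to head on the face fixed by the tether and gives the cis-fused syn dimer A2. Reductive scission of the strained, doubly benzylic C4–C4' bond and demethylation would finish.
- In favour: both coumarin halves of A1 come from simple condensations. The C3–C3' bond and the heterochiral relation of the halves follow from the syn geometry in one step.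
- Against: A1 is achiral and A2 is chiral, so without an effective chiral sensitiser the single enantiomer needs a resolution. β,β-Disubstituted coumarins dimerise reluctantly, and the excited-state addition is stepwise and reversible. The scission must break C4–C4' and not C3–C3'. Both new hydrogens must arrive on the face opposite the broken bond, since delivery with retention would give the 3,4-trans lactones. Ring B is carried as an oxidation-prone pentaoxygenated arene from the start.
- Comparison: on step economy and on the C3/C3' relationship this alternative is the better plan. On structure it gains convergence but gives up control of absolute configuration, which the chosen plan takes from a catalyst and an auxiliary. On mechanism, a triplet [2+2] through a 1,4-diradical stands against a thermal electrocyclic cascade whose constitution is fixed by connectivity.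

**Alternative 2:** Ring A is cut at C3–C4 and C2–O1, leading to aldehyde A3 (the ring B lactone with CH2CHO on C3') and benzylphenol A4.
- Forward key step: a chiral N-heterocyclic carbene and an oxidant turn A3 into an azolium enolate, Ag2O oxidises A4 to the ortho-quinone methide A5, and a formal [4+2] addition gives A6.
- Correction: A6 carries eight O-methyl groups, so it is the octamethyl ether of 27, not a heptamethyl ether.
- In favour: C3 and C4 are set together under catalyst control with the cis relationship usual for these annulations, ring A closes in the same step, and one demethylation remains.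
- Against: the enolate carbon of A3 sits next to C3', which is α to an aryl-ester lactone and epimerisable under the basic carbene conditions. The second annulation must place its centres heterochiral to the first, so the catalyst may have to work against the substrate. Making A3 by the same method needs the quinone methide of a pentaoxygenated phenol, which is weakly electrophilic and easily over-oxidised.
- Comparison: in control of C3/C4 and in the length of the end game this alternative is the better plan; in overall step count the two are about equal. On structure it keeps both arenes and builds only lactones, whereas the chosen plan builds the ring B arene and avoids a pentaoxygenated benzene until the end. On mechanism, ionic organocatalysis in base stands against a neutral thermal rearrangement that cannot touch C3 or C3'.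

**Alternative 3:** Both carboxyl carbons are cut off (C2–C3 and C2'–C3'), leading to the (Z)-alkene A7.
- Forward key step: Pd(O2CCF3)2 (divalent palladium) with benzoquinone as reoxidant adds CO and methanol twice to one face of A7 and gives the diester A8.
- In favour: syn addition to a Z-alkene gives the meso-like C3/C3' relationship stereospecifically. The two esters need not be told apart, because each closes onto its nearer arene, and A8 is one demethylation away from 27.
- Against: an internal alkene between two diarylmethyl groups inserts slowly. The allylic hydrogens at C4 and C4' are doubly benzylic, so β-hydride elimination, π-allyl formation and alkene migration threaten both centres. The alkene face must be chosen by two allylic centres of nearly the same shape. A7 itself needs two diarylmethines of opposite sense, one with a hindered pentamethoxyphenyl group.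
- Comparison: on the C3/C3' relationship, on ester differentiation and on the end game this alternative is the better plan; in step count it is equal or slightly shorter. On structure it carries ring B as a finished arene, while the chosen plan builds it and needs only one diarylmethine. On mechanism, a stereospecific organometallic syn insertion stands against a pericyclic ring expansion; the chosen plan is the safer one for the integrity of C4 and C4'.

Key step: step 13

Assumption: in step 2 whichever enantiomer of the bisphosphine delivers the (R)-adduct 5 is used.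

## Route

**Step 1**
Reactants: 1 4-methoxybenzaldehyde; 2 2,2-dimethyl-1,3-dioxane-4,6-dione (Meldrum's acid)
Product: 3 5-(4-methoxybenzylidene)-2,2-dimethyl-1,3-dioxane-4,6-dione
Conditions: H2O, 75 °C
Reagents that add atoms: none
Why: Knoevenagel condensation of an aromatic aldehyde with a cyclic malonate; the product is a doubly activated acceptor and should precipitate from water.

**Step 2**
Reactants: 3 5-(4-methoxybenzylidene)-2,2-dimethyl-1,3-dioxane-4,6-dione; 4 ethynyl(triisopropyl)silane
Product: 5 5-[(1R)-1-(4-methoxyphenyl)-3-(triisopropylsilyl)prop-2-yn-1-yl]-2,2-dimethyl-1,3-dioxane-4,6-dione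
Conditions: [Rh(OAc)(C2H4)2]2 (2.5 mol %), DTBM-SEGPHOS (5.5 mol %, the enantiomer that delivers 5), 1,4-dioxane, 60 °C
Reagents that add atoms: none
Why: Rhodium-catalysed asymmetric conjugate alkynylation of an arylidene Meldrum's acid with a silylacetylene; the alkynyl–rhodium species adds to the alkylidene and the chiral bisphosphine selects the face, which sets C4'. The bulky silyl group suppresses alkyne dimerisation.

**Step 3**
Reactants: 5 5-[(1R)-1-(4-methoxyphenyl)-3-(triisopropylsilyl)prop-2-yn-1-yl]-2,2-dimethyl-1,3-dioxane-4,6-dione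
Product: 7 (3R)-3-(4-methoxyphenyl)-5-(triisopropylsilyl)pent-4-ynoic acid, via malonic acid 6 (not isolated)
Conditions: DMF/H2O (10:1), 100 °C
Reagents that add atoms: water, O
Why: Hydrolysis of the acetonide-type diester and thermal decarboxylation of the malonic acid; C4' is not acidic under these neutral conditions.

**Step 4**
Reactants: 7 (3R)-3-(4-methoxyphenyl)-5-(triisopropylsilyl)pent-4-ynoic acid; 8 (4R)-4-benzyl-1,3-oxazolidin-2-one
Product: 10 (4R)-4-benzyl-3-[(3R)-3-(4-methoxyphenyl)-5-(triisopropylsilyl)pent-4-ynoyl]-1,3-oxazolidin-2-one, via mixed anhydride 9 (not isolated)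
Conditions: t-BuCOCl, Et3N, THF, −20 °C; then LiCl, 8, −20 → 23 °C
Reagents that add atoms: none
Why: N-acylation of the oxazolidinone through the pivalic mixed anhydride; attack goes to the less hindered carbonyl.

**Step 5**
Reactants: 10 (4R)-4-benzyl-3-[(3R)-3-(4-methoxyphenyl)-5-(triisopropylsilyl)pent-4-ynoyl]-1,3-oxazolidin-2-one; 11 methyl bromoacetate
Product: 12 methyl (3R,4R)-3-{[(4R)-4-benzyl-2-oxo-1,3-oxazolidin-3-yl]carbonyl}-4-(4-methoxyphenyl)-6-(triisopropylsilyl)hex-5-ynoate
Conditions: NaN(SiMe3)2, THF, −78 °C; 11, −78 → −40 °C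
Reagents that add atoms: none
Why: Evans alkylation; the chelated Z-enolate is shielded on one face by the benzyl group of the (R)-auxiliary, so the bromoacetate adds to the other face and sets C3'. The resident C4' centre (C4'–H in the enolate plane, electrophile anti to the aryl group) should work in the same direction.

**Step 6**
Reactants: 12 methyl (3R,4R)-3-{[(4R)-4-benzyl-2-oxo-1,3-oxazolidin-3-yl]carbonyl}-4-(4-methoxyphenyl)-6-(triisopropylsilyl)hex-5-ynoate
Product: 13 (2R)-4-methoxy-2-[(1R)-1-(4-methoxyphenyl)-3-(triisopropylsilyl)prop-2-yn-1-yl]-4-oxobutanoic acid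
Conditions: LiOH, H2O2, THF/H2O (3:1), 0 °C; aq. Na2SO3; 1 M HCl
Reagents that add atoms: hydrogen peroxide, OO
Why: Hydroperoxide cleavage of the N-acyl oxazolidinone at the exocyclic carbonyl; hydroperoxide is far more nucleophilic than hydroxide, so the methyl ester and the triisopropylsilyl alkyne should survive at 0 °C. The auxiliary is recovered.

**Step 7**
Reactants: 13 (2R)-4-methoxy-2-[(1R)-1-(4-methoxyphenyl)-3-(triisopropylsilyl)prop-2-yn-1-yl]-4-oxobutanoic acid; 1 4-methoxybenzaldehyde
Product: 15 methyl (3R,4S)-2-(4-methoxyphenyl)-4-[(1R)-1-(4-methoxyphenyl)-3-(triisopropylsilyl)prop-2-yn-1-yl]-5-oxooxolane-3-carboxylate (3,4-cis; both C2 epimers), via hydroxy acid 14 (not isolated)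
Conditions: LiN(iPr)2 (2.2 equiv), THF, −78 °C; 1, −78 °C; 1 M HCl; then TsOH·H2O (cat.), CH2Cl2, 23 °C
Reagents that add atoms: none
Why: Aldol addition of a succinate half-ester dianion followed by acid lactonisation; the carboxylate protects C3'–H, so only the CH2 next to the methyl ester is enolised. The lithium-bridged carboxylate/enolate chelate should send the aldehyde anti to the C4' chain, giving a temporary C3 configuration (CO2Me cis to that chain in the lactone). The carbinol configuration is irrelevant because C4 is ionised in step 8.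

**Step 8**
Reactants: 15 methyl (3R,4S)-2-(4-methoxyphenyl)-4-[(1R)-1-(4-methoxyphenyl)-3-(triisopropylsilyl)prop-2-yn-1-yl]-5-oxooxolane-3-carboxylate; 16 1,3,5-trimethoxybenzene
Product: 17 (2S,3S,4S)-3-(methoxycarbonyl)-4-(4-methoxyphenyl)-2-[(1R)-1-(4-methoxyphenyl)-3-(triisopropylsilyl)prop-2-yn-1-yl]-4-(2,4,6-trimethoxyphenyl)butanoic acid
Conditions: 16 (3 equiv), CF3SO3H (0.2 equiv), CH2Cl2/(CF3)2CHOH (4:1), −20 → 0 °C
Reagents that add atoms: none
Why: Friedel–Crafts alkylation through a chiral p-methoxybenzylic cation (SN1 opening of the γ-aryl lactone); allylic 1,3-strain keeps C3–H in the plane of the cation, and the arene should enter anti to the bulky C3' chain, which also carries the departing carboxylate. With the temporary C3 configuration this sets C4 as S, and the elimination/conjugate re-addition path predicts the same C4.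

**Step 9**
Reactants: 17 (2S,3S,4S)-3-(methoxycarbonyl)-4-(4-methoxyphenyl)-2-[(1R)-1-(4-methoxyphenyl)-3-(triisopropylsilyl)prop-2-yn-1-yl]-4-(2,4,6-trimethoxyphenyl)butanoic acid
Product: 18 (2S,3R,4S)-3-(methoxycarbonyl)-4-(4-methoxyphenyl)-2-[(1R)-1-(4-methoxyphenyl)-3-(triisopropylsilyl)prop-2-yn-1-yl]-4-(2,4,6-trimethoxyphenyl)butanoic acid
Conditions: LiN(iPr)2 (2.5 equiv), THF, −78 → −30 °C; then MeOH, −78 °C; 1 M HCl
Reagents that add atoms: none
Why: Epimerisation by enolisation and kinetic protonation, the usual way to anti-2,3-disubstituted succinates; the carboxylate shields C3'–H, so only C3 is enolised. The proton should arrive anti to the 2,4,6-trimethoxyphenyl group on C4 (C4–H in the enolate plane) and anti to the C4' chain of the lithium-bridged carboxylate; both effects give 3R.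

**Step 10**
Reactants: 18 (2S,3R,4S)-3-(methoxycarbonyl)-4-(4-methoxyphenyl)-2-[(1R)-1-(4-methoxyphenyl)-3-(triisopropylsilyl)prop-2-yn-1-yl]-4-(2,4,6-trimethoxyphenyl)butanoic acid
Product: 19 1-tert-butyl 4-methyl (2S,3R)-2-[(1R)-1-(4-methoxyphenyl)-3-(triisopropylsilyl)prop-2-yn-1-yl]-3-[(S)-(4-methoxyphenyl)(2,4,6-trimethoxyphenyl)methyl]butanedioate
Conditions: O-tert-butyl-N,N'-diisopropylisourea (4 equiv), CH2Cl2, 23 °C
Reagents that add atoms: O-tert-butyl-N,N'-diisopropylisourea, CC(C)N=C(OC(C)(C)C)NC(C)C
Why: O-alkylation of the acid by an isourea transfers tert-butyl under neutral conditions; this tolerates the hindered, epimerisable acid and avoids strong acid that could tert-butylate the trimethoxyphenyl ring.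

**Step 11**
Reactants: 19 1-tert-butyl 4-methyl (2S,3R)-2-[(1R)-1-(4-methoxyphenyl)-3-(triisopropylsilyl)prop-2-yn-1-yl]-3-[(S)-(4-methoxyphenyl)(2,4,6-trimethoxyphenyl)methyl]butanedioate
Product: 20 1-tert-butyl 4-methyl (2S,3R)-2-[(1S)-1-(4-methoxyphenyl)prop-2-yn-1-yl]-3-[(S)-(4-methoxyphenyl)(2,4,6-trimethoxyphenyl)methyl]butanedioate
Conditions: Bu4NF/AcOH (1:1), THF, 0 → 23 °C
Reagents that add atoms: none
Why: Fluoride desilylation of the alkyne, buffered with acetic acid so that the two ester α-positions are not enolised; the change of descriptor at C4' is only a change of priorities.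

**Step 12**
Reactants: 20 1-tert-butyl 4-methyl (2S,3R)-2-[(1S)-1-(4-methoxyphenyl)prop-2-yn-1-yl]-3-[(S)-(4-methoxyphenyl)(2,4,6-trimethoxyphenyl)methyl]butanedioate; 21 3,4-dimethoxycyclobut-3-ene-1,2-dione (dimethyl squarate)
Product: 22 1-tert-butyl 4-methyl (2S,3R)-2-[(1R)-3-(1-hydroxy-2,3-dimethoxy-4-oxocyclobut-2-en-1-yl)-1-(4-methoxyphenyl)prop-2-yn-1-yl]-3-[(S)-(4-methoxyphenyl)(2,4,6-trimethoxyphenyl)methyl]butanedioate (both carbinol epimers)
Conditions: LiN(iPr)2 (1.0 equiv), THF, −78 °C; then added to 21 (1.5 equiv), THF, −78 °C; aq. NH4Cl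
Reagents that add atoms: none
Why: Kinetic deprotonation of the sp C–H by one equivalent of amide base at −78 °C is much faster than enolisation of the hindered tertiary ester α-C–H bonds; 1,2-addition of the lithium acetylide to one carbonyl of a squarate ester is standard. Inverse addition keeps the squarate in excess, and the new carbinol centre is uncontrolled and irrelevant.

**Step 13**
Reactants: 22 1-tert-butyl 4-methyl (2S,3R)-2-[(1R)-3-(1-hydroxy-2,3-dimethoxy-4-oxocyclobut-2-en-1-yl)-1-(4-methoxyphenyl)prop-2-yn-1-yl]-3-[(S)-(4-methoxyphenyl)(2,4,6-trimethoxyphenyl)methyl]butanedioate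
Product: 24 1-tert-butyl 4-methyl (2S,3R)-2-[(R)-(4,5-dimethoxy-3,6-dioxocyclohexa-1,4-dien-1-yl)(4-methoxyphenyl)methyl]-3-[(S)-(4-methoxyphenyl)(2,4,6-trimethoxyphenyl)methyl]butanedioate, via dienylketene 23 (not isolated)
Conditions: p-xylene (0.01 M, degassed), 138 °C
Reagents that add atoms: none
Why: Moore rearrangement of a 4-alkynyl-4-hydroxycyclobutenone, the known thermal ring expansion of squarate-derived cyclobutenones to 2,3-dialkoxybenzoquinones. Heat opens the cyclobutenone by a conrotatory four-electron electrocyclic reaction in which the hydroxyl rotates outward, so the alkynyl group ends cis to the ketene in 23. The ketene carbon (future C5') then bonds to the distal alkyne carbon (future C4a'); this six-membered closure of the enyne–ketene gives a diradical with an aryl σ-radical at C8a', and transfer of the hydroxyl hydrogen to C8a' gives the quinone. No stereocentre is formed: both carbinol epimers of 22 converge, and C4', C3', C3 and C4 are untouched because the medium is neutral and free of base. The step needs six- over five-membered closure, which the sp3 substituent on the alkyne secures because it does not stabilise the vinyl radical of the five-membered mode. Regiochemistry is fixed by connectivity: the alkyne carbon bearing C4' becomes C4a' and the other becomes the unsubstituted C8a'. The intramolecular O–H transfer must outrun hydrogen abstraction from the chain, which high dilution and the adjacent hydroxyl favour.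

**Step 14**
Reactants: 24 1-tert-butyl 4-methyl (2S,3R)-2-[(R)-(4,5-dimethoxy-3,6-dioxocyclohexa-1,4-dien-1-yl)(4-methoxyphenyl)methyl]-3-[(S)-(4-methoxyphenyl)(2,4,6-trimethoxyphenyl)methyl]butanedioate
Product: 26 methyl (2R,3S)-2-[(3S,4R)-5,8-dihydroxy-6,7-dimethoxy-4-(4-methoxyphenyl)-2-oxochroman-3-yl]-3-(4-methoxyphenyl)-3-(2,4,6-trimethoxyphenyl)propanoate, via carboxylic acid 25 (not isolated)
Conditions: CF3CO2H/CH2Cl2 (1:4), 0 → 23 °C, Ar
Reagents that add atoms: none
Why: Acidolysis of the tert-butyl ester frees the C2' acid, which adds to C8a' of the protonated quinone in an intramolecular 6-endo oxa-Michael addition, the lactonising counterpart of the Thiele–Winter acyloxylation of quinones. Enolisation then aromatises ring B to the hydroquinone lactone; the six-membered closure is helped by the substituents on C3' and C4', and no stereocentre is touched.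

**Step 15**
Reactants: 26 methyl (2R,3S)-2-[(3S,4R)-5,8-dihydroxy-6,7-dimethoxy-4-(4-methoxyphenyl)-2-oxochroman-3-yl]-3-(4-methoxyphenyl)-3-(2,4,6-trimethoxyphenyl)propanoate
Product: 27 (3R,4S)-5,7-dihydroxy-4-(4-hydroxyphenyl)-3-[(3S,4R)-5,6,7,8-tetrahydroxy-4-(4-hydroxyphenyl)-2-oxochroman-3-yl]chroman-2-one
Conditions: BBr3 (15 equiv), CH2Cl2, −78 → 23 °C, Ar; then degassed H2O, 0 °C
Reagents that add atoms: none
Why: BBr3 cleaves the seven aryl methyl ethers; an ortho oxygen of ring A then attacks the methyl ester (transesterification, completed on acidic aqueous work-up) and closes the second dihydrocoumarin. The two ortho positions are equivalent, the ring B lactone is an aryl ester that resists BBr3, and exclusion of air protects the tetrahydroxyarene.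

## Compound list

1 | 4-methoxybenzaldehyde | COc1ccc(C=O)cc1 | starting material
2 | 2,2-dimethyl-1,3-dioxane-4,6-dione (Meldrum's acid) | CC1(C)OC(=O)CC(=O)O1 | starting material
3 | 5-(4-methoxybenzylidene)-2,2-dimethyl-1,3-dioxane-4,6-dione | COc1ccc(C=C2C(=O)OC(C)(C)OC2=O)cc1 | intermediate
4 | ethynyl(triisopropyl)silane | C#C[Si](C(C)C)(C(C)C)C(C)C | starting material
5 | 5-[(1R)-1-(4-methoxyphenyl)-3-(triisopropylsilyl)prop-2-yn-1-yl]-2,2-dimethyl-1,3-dioxane-4,6-dione | O=C1OC(C)(C)OC(=O)C1[C@@H](C#C[Si](C(C)C)(C(C)C)C(C)C)c1ccc(OC)cc1 | intermediate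
6 | 2-[(1R)-1-(4-methoxyphenyl)-3-(triisopropylsilyl)prop-2-yn-1-yl]propanedioic acid | OC(=O)C(C(=O)O)[C@@H](C#C[Si](C(C)C)(C(C)C)C(C)C)c1ccc(OC)cc1 | intermediate (not isolated)
7 | (3R)-3-(4-methoxyphenyl)-5-(triisopropylsilyl)pent-4-ynoic acid | OC(=O)C[C@@H](C#C[Si](C(C)C)(C(C)C)C(C)C)c1ccc(OC)cc1 | intermediate
8 | (4R)-4-benzyl-1,3-oxazolidin-2-one | O=C1N[C@H](Cc2ccccc2)CO1 | starting material
9 | (3R)-3-(4-methoxyphenyl)-5-(triisopropylsilyl)pent-4-ynoic pivalic anhydride | CC(C)(C)C(=O)OC(=O)C[C@@H](C#C[Si](C(C)C)(C(C)C)C(C)C)c1ccc(OC)cc1 | intermediate (not isolated)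
10 | (4R)-4-benzyl-3-[(3R)-3-(4-methoxyphenyl)-5-(triisopropylsilyl)pent-4-ynoyl]-1,3-oxazolidin-2-one | O=C(C[C@@H](C#C[Si](C(C)C)(C(C)C)C(C)C)c1ccc(OC)cc1)N1[C@H](Cc2ccccc2)COC1=O | intermediate
11 | methyl bromoacetate | COC(=O)CBr | starting material
12 | methyl (3R,4R)-3-{[(4R)-4-benzyl-2-oxo-1,3-oxazolidin-3-yl]carbonyl}-4-(4-methoxyphenyl)-6-(triisopropylsilyl)hex-5-ynoate | COC(=O)C[C@@H](C(=O)N1[C@H](Cc2ccccc2)COC1=O)[C@@H](C#C[Si](C(C)C)(C(C)C)C(C)C)c1ccc(OC)cc1 | intermediate
13 | (2R)-4-methoxy-2-[(1R)-1-(4-methoxyphenyl)-3-(triisopropylsilyl)prop-2-yn-1-yl]-4-oxobutanoic acid | COC(=O)C[C@@H](C(=O)O)[C@@H](C#C[Si](C(C)C)(C(C)C)C(C)C)c1ccc(OC)cc1 | intermediate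
14 | (2S,3R)-4-hydroxy-3-(methoxycarbonyl)-4-(4-methoxyphenyl)-2-[(1R)-1-(4-methoxyphenyl)-3-(triisopropylsilyl)prop-2-yn-1-yl]butanoic acid (both C4 epimers) | COc1ccc(cc1)C(O)[C@H](C(=O)OC)[C@@H](C(=O)O)[C@@H](C#C[Si](C(C)C)(C(C)C)C(C)C)c1ccc(OC)cc1 | intermediate (not isolated)
15 | methyl (3R,4S)-2-(4-methoxyphenyl)-4-[(1R)-1-(4-methoxyphenyl)-3-(triisopropylsilyl)prop-2-yn-1-yl]-5-oxooxolane-3-carboxylate (3,4-cis; both C2 epimers) | COC(=O)[C@H]1C(c2ccc(OC)cc2)OC(=O)[C@H]1[C@@H](C#C[Si](C(C)C)(C(C)C)C(C)C)c1ccc(OC)cc1 | intermediate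
16 | 1,3,5-trimethoxybenzene | COc1cc(OC)cc(OC)c1 | starting material
17 | (2S,3S,4S)-3-(methoxycarbonyl)-4-(4-methoxyphenyl)-2-[(1R)-1-(4-methoxyphenyl)-3-(triisopropylsilyl)prop-2-yn-1-yl]-4-(2,4,6-trimethoxyphenyl)butanoic acid | COc1cc(OC)cc(OC)c1[C@H](c1ccc(OC)cc1)[C@H](C(=O)OC)[C@@H](C(=O)O)[C@@H](C#C[Si](C(C)C)(C(C)C)C(C)C)c1ccc(OC)cc1 | intermediate
18 | (2S,3R,4S)-3-(methoxycarbonyl)-4-(4-methoxyphenyl)-2-[(1R)-1-(4-methoxyphenyl)-3-(triisopropylsilyl)prop-2-yn-1-yl]-4-(2,4,6-trimethoxyphenyl)butanoic acid | COc1cc(OC)cc(OC)c1[C@H](c1ccc(OC)cc1)[C@@H](C(=O)OC)[C@@H](C(=O)O)[C@@H](C#C[Si](C(C)C)(C(C)C)C(C)C)c1ccc(OC)cc1 | intermediate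
19 | 1-tert-butyl 4-methyl (2S,3R)-2-[(1R)-1-(4-methoxyphenyl)-3-(triisopropylsilyl)prop-2-yn-1-yl]-3-[(S)-(4-methoxyphenyl)(2,4,6-trimethoxyphenyl)methyl]butanedioate | COc1cc(OC)cc(OC)c1[C@H](c1ccc(OC)cc1)[C@@H](C(=O)OC)[C@@H](C(=O)OC(C)(C)C)[C@@H](C#C[Si](C(C)C)(C(C)C)C(C)C)c1ccc(OC)cc1 | intermediate
20 | 1-tert-butyl 4-methyl (2S,3R)-2-[(1S)-1-(4-methoxyphenyl)prop-2-yn-1-yl]-3-[(S)-(4-methoxyphenyl)(2,4,6-trimethoxyphenyl)methyl]butanedioate | COc1cc(OC)cc(OC)c1[C@H](c1ccc(OC)cc1)[C@@H](C(=O)OC)[C@@H](C(=O)OC(C)(C)C)[C@@H](C#C)c1ccc(OC)cc1 | intermediate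
21 | 3,4-dimethoxycyclobut-3-ene-1,2-dione (dimethyl squarate) | COC1=C(OC)C(=O)C1=O | starting material
22 | 1-tert-butyl 4-methyl (2S,3R)-2-[(1R)-3-(1-hydroxy-2,3-dimethoxy-4-oxocyclobut-2-en-1-yl)-1-(4-methoxyphenyl)prop-2-yn-1-yl]-3-[(S)-(4-methoxyphenyl)(2,4,6-trimethoxyphenyl)methyl]butanedioate (both carbinol epimers) | COc1cc(OC)cc(OC)c1[C@H](c1ccc(OC)cc1)[C@@H](C(=O)OC)[C@@H](C(=O)OC(C)(C)C)[C@@H](C#CC1(O)C(OC)=C(OC)C1=O)c1ccc(OC)cc1 | intermediate
23 | dienylketene from ring opening of 22 (alkynyl cis to the ketenyl group) | COc1cc(OC)cc(OC)c1[C@H](c1ccc(OC)cc1)[C@@H](C(=O)OC)[C@@H](C(=O)OC(C)(C)C)[C@@H](C#C/C(O)=C(/OC)C(OC)=C=O)c1ccc(OC)cc1 | intermediate (not isolated)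
24 | 1-tert-butyl 4-methyl (2S,3R)-2-[(R)-(4,5-dimethoxy-3,6-dioxocyclohexa-1,4-dien-1-yl)(4-methoxyphenyl)methyl]-3-[(S)-(4-methoxyphenyl)(2,4,6-trimethoxyphenyl)methyl]butanedioate | COc1cc(OC)cc(OC)c1[C@H](c1ccc(OC)cc1)[C@@H](C(=O)OC)[C@@H](C(=O)OC(C)(C)C)[C@@H](C1=CC(=O)C(OC)=C(OC)C1=O)c1ccc(OC)cc1 | intermediate
25 | (2S,3R,4S)-2-[(R)-(4,5-dimethoxy-3,6-dioxocyclohexa-1,4-dien-1-yl)(4-methoxyphenyl)methyl]-3-(methoxycarbonyl)-4-(4-methoxyphenyl)-4-(2,4,6-trimethoxyphenyl)butanoic acid | COc1cc(OC)cc(OC)c1[C@H](c1ccc(OC)cc1)[C@@H](C(=O)OC)[C@@H](C(=O)O)[C@@H](C1=CC(=O)C(OC)=C(OC)C1=O)c1ccc(OC)cc1 | intermediate (not isolated)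
26 | methyl (2R,3S)-2-[(3S,4R)-5,8-dihydroxy-6,7-dimethoxy-4-(4-methoxyphenyl)-2-oxochroman-3-yl]-3-(4-methoxyphenyl)-3-(2,4,6-trimethoxyphenyl)propanoate | COc1cc(OC)cc(OC)c1[C@H](c1ccc(OC)cc1)[C@@H](C(=O)OC)[C@H]1C(=O)Oc2c(O)c(OC)c(OC)c(O)c2[C@H]1c1ccc(OC)cc1 | intermediate
27 | (3R,4S)-5,7-dihydroxy-4-(4-hydroxyphenyl)-3-[(3S,4R)-5,6,7,8-tetrahydroxy-4-(4-hydroxyphenyl)-2-oxochroman-3-yl]chroman-2-one | O=C1Oc2cc(O)cc(O)c2[C@H](c2ccc(O)cc2)[C@@H]1[C@H]1C(=O)Oc2c(O)c(O)c(O)c(O)c2[C@H]1c1ccc(O)cc1 | target

## Step count and least certain steps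

Total step count: 15. Longest linear sequence: 15 steps (1 to 27; the route is fully linear, with 4, 8, 11, 16 and 21 entering as reagent-like building blocks).

**Step 13 (key step).** The aryl σ-radical at C8a' may take hydrogen from the chain (1,5-transfer from C3'–H) instead of from the hydroxyl, or the ketene may close in the five-membered mode; either diverts the diradical. The fallback joins the same two components without radicals. It sets out from 20 and 21 and returns at 24. Oxidative insertion of CoCl(PPh3)3 (monovalent cobalt) into the C1–C2 bond of 21 gives the maleoylcobalt complex CoCl(PPh3)2[C(O)C(OMe)=C(OMe)C(O)] F1 (trivalent cobalt). After chloride abstraction with AgBF4 in acetonitrile, F1 inserts the terminal alkyne 20, and reductive elimination closes quinone 24. This is the known quinone synthesis from cyclobutenediones and alkynes through maleoyl–metal complexes.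

**Step 8.** The arene may attack the cation on the face syn to the C3' chain, which would give the C4 epimer. Selectivity may also erode through ionisation, elimination and re-addition. The fallback exchanges the roles of the two arenes, which inverts the outcome at C4 under the same facial preference. It sets out from 13 and returns at 17. The dianion of 13 is added to 2,4,6-trimethoxybenzaldehyde and lactonised to methyl (3R,4S)-4-[(1R)-1-(4-methoxyphenyl)-3-(triisopropylsilyl)prop-2-yn-1-yl]-5-oxo-2-(2,4,6-trimethoxyphenyl)oxolane-3-carboxylate F2. The very stable 2,4,6-trimethoxybenzylic cation from F2 is then trapped at the para position of anisole (solvent quantity, catalytic CF3SO3H) to give 17.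

**Step 9.** Enolisation of the hindered C3–H may be incomplete, the propargylic C4'–H may be deprotonated in competition, or the protonation may be unselective. The fallback sets the final C3 configuration in the C–C bond-forming step and avoids any late enolisation. It sets out from 13 and returns at 18. Silylation of the dianion of 13 with Me3SiCl gives trimethylsilyl (2S)-4-methoxy-2-[(1R)-1-(4-methoxyphenyl)-3-(triisopropylsilyl)prop-2-yn-1-yl]-4-(trimethylsilyloxy)but-3-enoate F3. A Mukaiyama aldol addition of F3 to 2,4,6-trimethoxybenzaldehyde (BF3·OEt2, open transition state without a lithium chelate, electrophile anti to the C4' chain) and acid lactonisation would give the 3,4-trans lactone methyl (3S,4S)-4-[(1R)-1-(4-methoxyphenyl)-3-(triisopropylsilyl)prop-2-yn-1-yl]-5-oxo-2-(2,4,6-trimethoxyphenyl)oxolane-3-carboxylate F4. Friedel–Crafts opening of F4 with anisole, with attack anti to the C3' chain, gives 18 directly.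

**Step 14.** Conjugate addition of the acid to the doubly methoxylated quinone may be slow. That would leave time for tert-butyl cations to alkylate the trimethoxyphenyl ring, for redox exchange between product hydroquinone and unreacted quinone, or for acid-induced ionisation at C4. The fallback avoids the tert-butyl ester and the strong acid. It sets out from 18 and returns at 26. Buffered desilylation of 18 (Bu4NF/AcOH) gives (2S,3R,4S)-3-(methoxycarbonyl)-4-(4-methoxyphenyl)-2-[(1S)-1-(4-methoxyphenyl)prop-2-yn-1-yl]-4-(2,4,6-trimethoxyphenyl)butanoic acid F5. Two equivalents of LiN(iPr)2 form the carboxylate/acetylide, in which the carboxylate also protects C3'–H. Addition to 21 gives (2S,3R,4S)-2-[(1R)-3-(1-hydroxy-2,3-dimethoxy-4-oxocyclobut-2-en-1-yl)-1-(4-methoxyphenyl)prop-2-yn-1-yl]-3-(methoxycarbonyl)-4-(4-methoxyphenyl)-4-(2,4,6-trimethoxyphenyl)butanoic acid F6. Thermolysis of F6 as in step 13 gives 25, whose free acid should add to the quinone under the thermal, acid-free conditions to give 26.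

## Further compounds

F1 | step 13 | chlorobis(triphenylphosphine)(2,3-dimethoxymaleoyl)cobalt, CoCl(PPh3)2[C(O)C(OMe)=C(OMe)C(O)] | COC1=C(OC)C(=O)[Co](Cl)([P](c2ccccc2)(c2ccccc2)c2ccccc2)([P](c2ccccc2)(c2ccccc2)c2ccccc2)C1=O
F2 | step 8 | methyl (3R,4S)-4-[(1R)-1-(4-methoxyphenyl)-3-(triisopropylsilyl)prop-2-yn-1-yl]-5-oxo-2-(2,4,6-trimethoxyphenyl)oxolane-3-carboxylate (3,4-cis; both C2 epimers) | COC(=O)[C@H]1C(c2c(OC)cc(OC)cc2OC)OC(=O)[C@H]1[C@@H](C#C[Si](C(C)C)(C(C)C)C(C)C)c1ccc(OC)cc1
F3 | step 9 | trimethylsilyl (2S)-4-methoxy-2-[(1R)-1-(4-methoxyphenyl)-3-(triisopropylsilyl)prop-2-yn-1-yl]-4-(trimethylsilyloxy)but-3-enoate | COC(O[Si](C)(C)C)=C[C@@H](C(=O)O[Si](C)(C)C)[C@@H](C#C[Si](C(C)C)(C(C)C)C(C)C)c1ccc(OC)cc1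
F4 | step 9 | methyl (3S,4S)-4-[(1R)-1-(4-methoxyphenyl)-3-(triisopropylsilyl)prop-2-yn-1-yl]-5-oxo-2-(2,4,6-trimethoxyphenyl)oxolane-3-carboxylate (3,4-trans; both C2 epimers) | COC(=O)[C@@H]1C(c2c(OC)cc(OC)cc2OC)OC(=O)[C@H]1[C@@H](C#C[Si](C(C)C)(C(C)C)C(C)C)c1ccc(OC)cc1
F5 | step 14 | (2S,3R,4S)-3-(methoxycarbonyl)-4-(4-methoxyphenyl)-2-[(1S)-1-(4-methoxyphenyl)prop-2-yn-1-yl]-4-(2,4,6-trimethoxyphenyl)butanoic acid | COc1cc(OC)cc(OC)c1[C@H](c1ccc(OC)cc1)[C@@H](C(=O)OC)[C@@H](C(=O)O)[C@@H](C#C)c1ccc(OC)cc1
F6 | step 14 | (2S,3R,4S)-2-[(1R)-3-(1-hydroxy-2,3-dimethoxy-4-oxocyclobut-2-en-1-yl)-1-(4-methoxyphenyl)prop-2-yn-1-yl]-3-(methoxycarbonyl)-4-(4-methoxyphenyl)-4-(2,4,6-trimethoxyphenyl)butanoic acid (both carbinol epimers) | COc1cc(OC)cc(OC)c1[C@H](c1ccc(OC)cc1)[C@@H](C(=O)OC)[C@@H](C(=O)O)[C@@H](C#CC1(O)C(OC)=C(OC)C1=O)c1ccc(OC)cc1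
A1 | alternative 1 | 1,1,3,3-tetraisopropyldisiloxane-1,3-diyl bis-ether linking the 4-oxyphenyl groups of a 5,7-dimethoxy-4-arylcoumarin and a 5,6,7,8-tetramethoxy-4-arylcoumarin | O=C1C=C(c2ccc(O[Si](C(C)C)(C(C)C)O[Si](C(C)C)(C(C)C)Oc3ccc(cc3)C3=CC(=O)Oc4c(OC)c(OC)c(OC)c(OC)c34)cc2)c2c(OC)cc(OC)cc2O1
A2 | alternative 1 | tethered syn head-to-head cyclobutane dimer | O=C1Oc2cc(OC)cc(OC)c2[C@@]3(c2ccc(O[Si](C(C)C)(C(C)C)O[Si](C(C)C)(C(C)C)O4)cc2)[C@@H]1[C@H]1C(=O)Oc2c(OC)c(OC)c(OC)c(OC)c2[C@]13c1ccc4cc1
A3 | alternative 2 | 2-[(3R,4R)-5,6,7,8-tetramethoxy-4-(4-methoxyphenyl)-2-oxochroman-3-yl]acetaldehyde | O=CC[C@H]1C(=O)Oc2c(OC)c(OC)c(OC)c(OC)c2[C@H]1c1ccc(OC)cc1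
A4 | alternative 2 | 3,5-dimethoxy-2-(4-methoxybenzyl)phenol | COc1ccc(Cc2c(O)cc(OC)cc2OC)cc1
A5 | alternative 2 | 3,5-dimethoxy-6-(4-methoxybenzylidene)cyclohexa-2,4-dien-1-one (ortho-quinone methide) | O=C1C=C(OC)C=C(OC)C1=Cc1ccc(OC)cc1
A6 | alternative 2 | octamethyl ether of 27 | O=C1Oc2cc(OC)cc(OC)c2[C@H](c2ccc(OC)cc2)[C@@H]1[C@H]1C(=O)Oc2c(OC)c(OC)c(OC)c(OC)c2[C@H]1c1ccc(OC)cc1
A7 | alternative 3 | (Z)-1,4-bis(4-methoxyphenyl)-1-(2,4,6-trimethoxyphenyl)-4-(pentamethoxyphenyl)but-2-ene | COc1cc(OC)cc(OC)c1[C@H](c1ccc(OC)cc1)/C=C\[C@@H](c1c(OC)c(OC)c(OC)c(OC)c1OC)c1ccc(OC)cc1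
A8 | alternative 3 | dimethyl 2-[(4-methoxyphenyl)(pentamethoxyphenyl)methyl]-3-[(4-methoxyphenyl)(2,4,6-trimethoxyphenyl)methyl]butanedioate | COc1cc(OC)cc(OC)c1[C@H](c1ccc(OC)cc1)[C@@H](C(=O)OC)[C@@H](C(=O)OC)[C@@H](c1c(OC)c(OC)c(OC)c(OC)c1OC)c1ccc(OC)cc1
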